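Compound numbers refer to the steps and the compound list below; 22 is the target.

## Analysis of the target

- The target 22 is a chalcone whose ketone-bearing ring (ring A) is fused to a dihydropyran. The core is a chroman: O1, C2 with two methyl groups, C3 with a secondary hydroxyl, an unsubstituted C4 methylene, and the benzene carbons C4a to C8a.
- Ring A is pentasubstituted. C5 carries a free phenol, C6 the (E)-3-(4-hydroxyphenyl)propenoyl group, C7 a methoxy group, and only C8 carries hydrogen.
- C3 is the only stereocentre (R). It lies between the quaternary C2 and the benzylic C4, has no neighbouring stereocentre to relay from, and must be set by a reagent or catalyst. The E olefin is the only other stereochemical element.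
- The sensitive part is the 2'-hydroxychalcone. The C5 phenol can add to the enone to give a flavanone under acid or base, the enone is reducible and a Michael acceptor, and the trioxygenated ring is easily oxidised or over-substituted.
- The difficulty is twofold. A lone carbinol must be made enantiomerically pure next to a quaternary ether carbon. Three oxygens of one benzene ring must also end up different (ring ether at C8a, free OH at C5, methyl ether at C7), with the acyl group at C6 and not at C8.
- The strategy rests on two features. The C4 methylene (on C4a) and O1 (on C8a) are ortho neighbours on ring A, the pattern left by an ortho-quinone methide. C3 carries oxygen like the α-carbon of a glycolic acid derivative whose carboxyl carbon becomes C2.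
- The aromatic partner can stay mirror-symmetric, with two equivalent oxygens flanking the benzylic carbon, until the pyran ring closes.

## Retrosynthetic reasoning

**22 from 21.** The last disconnection removes the three methoxymethyl groups on O3, O5 and the ring B phenol. They are needed because the preceding step uses an aryllithium, and an aryl acetal both survives that step and directs it. The forward reaction must cleave one alkyl and two aryl acetals without closing the C5 phenol onto the enone.

**21 from 16 and 19.** The C6–C(=O) bond is cut. C6 lies between the acetal oxygen on C5 and the methoxy group on C7, the classical site for directed metalation. Cutting the Cα–Cβ bond of the enone instead (an aldol) would first need an acetyl group at C6, one more step on the main line. The gain is convergence: amide 19, made in two steps from acid 17 through 18, brings the whole cinnamoyl unit with its E geometry in place. The forward step must metalate C6 and not C8 (aryllithium 20), and must add once, at the carbonyl.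

**16 from 14 through 15.** This is a protecting-group exchange. The silyl ether on O5 is what the key step needs, but it cannot direct the metalation and would migrate to carbon in an ortho-lithiated species. It is removed (15) and both hydroxyls are capped as acetals (16).

**14 from 10 through 11, 12 and 13.** The two C2–CH3 bonds are traced back to the lactone carbonyl of 10. The carbonyl carbon becomes a methylidene (11), the olefin a spiro cyclopropane (12), and the cyclopropane is opened by hydrogenolysis, the benzyl ether being removed on the way (13). This was preferred to double addition of a methyl nucleophile because it never opens the ring and never places an enolisable ketone or a carbocation next to C3.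

**10 from 5 and 7.** This is the strategic disconnection. C3–C4 and O1–C2 are cut together, which takes the pyran ring apart into two pieces:
- ortho-quinone methide 8, a one-carbon benzylic electrophile with an ortho oxygen, released from acetate 5;
- azolium enolate 9, a two-carbon acyl unit with oxygen on its α-carbon, formed from acyl imidazole 7 and a chiral carbene.

It is the only cut that makes the ring and the stereocentre in one step. Because 5 is symmetric, either silyloxy group can be unmasked; the same quinone methide forms and the other silyloxy group becomes the C5 oxygen. The forward step needs only enantiofacial control at the enolate carbon.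

**5 from 1, and 7 from 6.** Acetate 5 is reached by functional-group changes on aldehyde 1: methylation of the 4-hydroxyl (2), silylation of the two remaining phenols (3), reduction (4) and acetylation. Acyl imidazole 7 is the activated form of acid 6. Neither sequence makes a stereocentre or a C–C bond, so the risk of the route sits in step 6.

## Alternatives that were turned down

**Alternative 1:** aryne insertion.
- Disconnection: the C5–O and C6–C(acyl) bonds of ring A are cut together and traced to an aryne spanning C5 and C6 of a preformed chroman.
- Forward key step: fluoride releases the aryne from the ortho-silyl aryl triflate A2. The carboxylate of acetic acid A3 adds at C5, the aryne carbon remote from the C7 methoxy group. The aryl anion that develops at C6 takes the acetyl group from oxygen, and hydroxy ketone A1 results.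
- For: one operation creates the ortho-hydroxy aryl ketone, and the methoxy group polarises the aryne in the required sense. A1 is one aldol condensation and a deprotection away from 22. On placing the acyl group this is better secured than the C6-versus-C8 competition that the metalation of 16 has to win.
- Against: the step does nothing for the pyran ring or for C3, which would have to be made first by other means. A2 is itself a chroman functionalised at both C5 and C6, so the regiochemical burden is moved into a multistep preparation and not removed. Protonation of the aryl anion by the acid competes with acyl transfer.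
- Comparison: it is clearly longer. In exchange for weaker C6 control, the chosen route makes ring, stereocentre and oxygenation pattern in one convergent step on a symmetric arene, and meets the C6 question once, late, on a simple substrate.

**Alternative 2:** benzannulation onto a dihydropyran.
- Disconnection: ring A is taken apart completely (C4a–C5, C5–C6, C7–C8 and C8–C8a) and rebuilt on an enantiopure dihydropyran.
- Forward key step: irradiation of diazo ketone A5 triggers a Wolff rearrangement to a vinylketene, which adds to ynol ether A6 in a (2+2) sense. The vinylcyclobutenone opens to a dienylketene, which closes by 6π electrocyclisation and tautomerises to phenol A4.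
- For: every substituent of ring A is placed by the connectivity of the two partners, so no arene regiochemistry has to be controlled. On this point it is stronger than both the symmetric-arene device and the C6 metalation of the chosen route.
- Against: C3 must already be present in A5, so a separate asymmetric synthesis of a 3-oxygenated 2,2-dimethyl dihydropyran with an acyl group on the enol ether carbon is needed first. A6 is a sensitive, doubly functionalised alkyne. The cascade must deliver a benzene with a bulky acetal wedged between OH and OMe. The acetal of A4 must then be unveiled and turned into the enone by addition and oxidation.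
- Comparison: the sequence is photochemical and long. The chosen route starts from an inexpensive trioxygenated benzaldehyde and creates the stereocentre in the ring-forming step.

**Alternative 3:** palladium C–O ring closure after dihydroxylation.
- Disconnection: C8a–O1, with the C3 stereocentre traced to an asymmetric dihydroxylation of a prenyl side chain.
- Forward key step: the tertiary alkoxide of triflate A8 undergoes intramolecular C–O coupling at C8a on zerovalent palladium carrying a bulky di-tert-butyl biaryl phosphine. This gives chroman A7, which already carries the C6 acetyl group.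
- For: dihydroxylation of a trisubstituted olefin is one of the most predictable ways to set a secondary carbinol. On this point it is stronger than a carbene-catalysed annulation with an untested α-alkoxy enolate. The acetyl group is para to the triflate and aids oxidative addition, and the acyl position is fixed from the start.
- Against: A8 is a benzene with five different substituents. Each of the three oxygens must be distinguished (triflate, acetal, methyl ether) and the prenyl group put on carbon regioselectively, which costs a long run of selective protections. The secondary hydroxyl must be masked in the presence of the tertiary one. Reductive elimination to a tertiary alkyl aryl ether is slow, and under base, triflate cleavage at sulfur and α-arylation or aldol chemistry of the methyl ketone compete.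
- Comparison: the chosen route gives up some predictability in the stereo-defining step, but it closes the ring and sets C3 in one operation, keeps the arene symmetric up to that point, and is shorter.

Key step: step 6

Assumption: the antipode of the aminoindanol-derived triazolium salt that exposes the Re face of the α-carbon of enolate 9 is taken to be the (5aS,10bR) salt. If the first run gives the 3S lactone, the (5aR,10bS) salt is used instead and nothing else changes.

## Route

Step 1
Reactants: 1 2,4,6-trihydroxybenzaldehyde
Product: 2 2,6-dihydroxy-4-methoxybenzaldehyde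
Conditions: Me2SO4 (1.0 equiv), K2CO3 (1.0 equiv), acetone, 0 °C to rt
Reagents that add atoms: dimethyl sulfate, COS(=O)(=O)OC
Why: Williamson O-methylation; the 4-hydroxyl is the most acidic (para to the formyl group and not held in a hydrogen bond to it), so one equivalent of weak base gives the 4-phenoxide, and the hard electrophile favours O- over C-methylation.

Step 2
Reactants: 2 2,6-dihydroxy-4-methoxybenzaldehyde
Product: 3 2,6-bis(tert-butyldimethylsilyloxy)-4-methoxybenzaldehyde
Conditions: TBSCl (2.5 equiv), imidazole (5 equiv), DMF, rt
Reagents that add atoms: tert-butyldimethylsilyl chloride, CC(C)(C)[Si](C)(C)Cl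
Why: Imidazole-promoted silylation of phenols; excess reagent overcomes the hydrogen bonding of the two ortho hydroxyls to the aldehyde, which is itself untouched.

Step 3
Reactants: 3 2,6-bis(tert-butyldimethylsilyloxy)-4-methoxybenzaldehyde
Product: 4 [2,6-bis(tert-butyldimethylsilyloxy)-4-methoxyphenyl]methanol
Conditions: NaBH4, MeOH–THF, 0 °C
Reagents that add atoms: none
Why: Hydride reduction of an aryl aldehyde; in the protic medium at 0 °C the benzylic alkoxide is protonated before an aryl-to-alkyl silyl shift can occur.

Step 4
Reactants: 4 [2,6-bis(tert-butyldimethylsilyloxy)-4-methoxyphenyl]methanol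
Product: 5 [2,6-bis(tert-butyldimethylsilyloxy)-4-methoxyphenyl]methyl acetate
Conditions: Ac2O, Et3N, 4-(dimethylamino)pyridine (cat.), CH2Cl2, 0 °C
Reagents that add atoms: acetic anhydride, CC(=O)OC(C)=O
Why: Nucleophile-catalysed acylation of a primary alcohol; basic, non-ionising conditions and chromatography on triethylamine-deactivated silica should keep the very electron-rich benzylic ester from solvolysing.

Step 5
Reactants: 6 benzyloxyacetic acid
Product: 7 2-(benzyloxy)-1-(1H-imidazol-1-yl)ethan-1-one
Conditions: 1,1'-carbonyldiimidazole (1.1 equiv), CH2Cl2, rt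
Reagents that add atoms: 1,1'-carbonyldiimidazole, O=C(n1ccnc1)n1ccnc1
Why: Carboxylic acid activation with carbonyldiimidazole; loss of CO2 drives formation of the acyl imidazole, which can be washed, dried and stored cold.

Step 6
Reactants: 5 [2,6-bis(tert-butyldimethylsilyloxy)-4-methoxyphenyl]methyl acetate; 7 2-(benzyloxy)-1-(1H-imidazol-1-yl)ethan-1-one (1.5 equiv)
Product: 10 (3R)-3-(benzyloxy)-5-(tert-butyldimethylsilyloxy)-7-methoxychroman-2-one, via ortho-quinone methide 8 (not isolated), via azolium enolate 9 (not isolated)
Conditions: (5aS,10bR)-2-(2,4,6-trimethylphenyl)-5a,10b-dihydro-4H,6H-indeno[2,1-b][1,2,4]triazolo[4,3-d][1,4]oxazin-2-ium tetrafluoroborate (10 mol %), CsF (1.2 equiv), 18-crown-6 (1.2 equiv), 4 Å MS, THF, −20 °C to rt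
Reagents that add atoms: none
Why: Fluoride removes one of the two equivalent silyl groups of 5 and the phenoxide expels acetate in a 1,4-elimination to give ortho-quinone methide 8; in parallel the triazolylidene formed from the salt attacks acyl imidazole 7, and deprotonation of the acyl azolium by acetate or imidazolide gives the (Z)-azolium enolate 9. The enolate α-carbon adds to the exocyclic methylene of 8 in a Michael-type step driven by rearomatisation (C3–C4), and the phenoxide so formed is acylated by the acyl azolium (O1–C2), which releases the carbene. The closest known reaction type is the carbene-catalysed formal (4+2) annulation of azolium enolates from acyl imidazoles with fluoride-generated ortho-quinone methides to 3,4-dihydrocoumarins; the α-benzyloxy group and the acetate leaving group are the only changes. The pyranone ring closes by a 6-exo-trig acyl substitution at the acyl azolium carbon. C3 is the only new stereocentre and is controlled by the catalyst: the fused aminoindanol backbone and the N-aryl group shield one face of the planar enolate, and bond formation on the Re face of the α-carbon (OBn > C2 > H) gives 3R. The methylene terminus of 8 is not prochiral, and because 5 has a mirror plane through C1 and C4 of its benzene ring the two silyloxy groups are equivalent, so only enantiofacial selectivity and mono-desilylation are needed, the latter secured by using little more than one equivalent of CsF. Only weak bases are present (acetate, imidazole, a near-stoichiometric charge of fluoride), which at low temperature should leave the C3–H of 10 in place.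

Step 7
Reactants: 10 (3R)-3-(benzyloxy)-5-(tert-butyldimethylsilyloxy)-7-methoxychroman-2-one
Product: 11 (3R)-3-(benzyloxy)-5-(tert-butyldimethylsilyloxy)-7-methoxy-2-methylidenechromane
Conditions: (C5H5)2Ti(CH3)2 (3 equiv), toluene, pyridine (1 mol %), 65 °C, dark
Reagents that add atoms: dimethyltitanocene (C5H5)2Ti(CH3)2, [CH3-].[CH3-].[Ti+4].c1cc[cH-]c1.c1cc[cH-]c1
Why: Petasis methylenation; thermolysis gives the titanium methylidene, which undergoes (2+2) addition to the lactone carbonyl and cycloreversion to the exocyclic enol ether, and the reagent is not basic enough to enolise the lactone, so C3 is untouched. The product is kept base-buffered and used at once.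

Step 8
Reactants: 11 (3R)-3-(benzyloxy)-5-(tert-butyldimethylsilyloxy)-7-methoxy-2-methylidenechromane
Product: 12 (3R)-3-(benzyloxy)-5-(tert-butyldimethylsilyloxy)-7-methoxyspiro[chromane-2,1'-cyclopropane]
Conditions: Et2Zn (3 equiv), CH2I2 (6 equiv), CH2Cl2, 0 °C to rt
Reagents that add atoms: diiodomethane, ICI
Why: Simmons–Smith cyclopropanation in the Furukawa variant; the electron-rich 1,1-disubstituted enol ether is among the fastest olefins toward the electrophilic zinc carbenoid, and no stereocentre arises because the two new methylene groups are equivalent.

Step 9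
Reactants: 12 (3R)-3-(benzyloxy)-5-(tert-butyldimethylsilyloxy)-7-methoxyspiro[chromane-2,1'-cyclopropane]
Product: 14 (3R)-5-(tert-butyldimethylsilyloxy)-7-methoxy-2,2-dimethylchroman-3-ol, via spirocyclopropyl alcohol 13 (not isolated)
Conditions: H2 (1 atm), Pd/C, EtOAc, rt; then AcOH, PtO2, H2 (3 atm), rt
Reagents that add atoms: none
Why: Catalytic hydrogenolysis in two stages: palladium first cleaves the benzyl ether without opening the cyclopropane, then platinum in acetic acid cleaves the least hindered CH2–CH2 bond of the spiro cyclopropane (remote from the oxygen-bearing quaternary carbon), leaving two methyl groups on C2. Removing the benzyl group first avoids saturation of its ring over platinum.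

Step 10
Reactants: 14 (3R)-5-(tert-butyldimethylsilyloxy)-7-methoxy-2,2-dimethylchroman-3-ol
Product: 15 (3R)-7-methoxy-2,2-dimethylchromane-3,5-diol
Conditions: Bu4NF (1.1 equiv), THF, 0 °C; aq NH4Cl
Reagents that add atoms: none
Why: Fluoride-mediated cleavage of an aryl silyl ether, driven by the Si–F bond; the secondary alcohol and the chroman are inert.

Step 11
Reactants: 15 (3R)-7-methoxy-2,2-dimethylchromane-3,5-diol
Product: 16 (3R)-7-methoxy-3,5-bis(methoxymethoxy)-2,2-dimethylchromane
Conditions: NaH (3 equiv), MOMCl (3 equiv), THF–DMF, 0 °C to rt
Reagents that add atoms: chloromethyl methyl ether, COCCl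
Why: Williamson-type acetal formation; both the phenoxide and the hindered secondary alkoxide are alkylated by the highly reactive chloromethyl ether.

Step 12
Reactants: 17 (E)-4-hydroxycinnamic acid
Product: 18 (E)-3-(4-hydroxyphenyl)-N-methoxy-N-methylprop-2-enamide
Conditions: MeNH(OMe)·HCl, EDC·HCl, 1-hydroxybenzotriazole, Et3N, DMF, 0 °C to rt
Reagents that add atoms: N,O-dimethylhydroxylamine hydrochloride, CNOC.Cl
Why: Carbodiimide amide coupling through the benzotriazolyl ester; the amine is far more nucleophilic than the phenol, so no phenol protection is needed, and the E olefin is unaffected.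

Step 13
Reactants: 18 (E)-3-(4-hydroxyphenyl)-N-methoxy-N-methylprop-2-enamide
Product: 19 (E)-N-methoxy-3-[4-(methoxymethoxy)phenyl]-N-methylprop-2-enamide
Conditions: MOMCl, i-Pr2NEt, CH2Cl2, 0 °C to rt
Reagents that add atoms: chloromethyl methyl ether, COCCl
Why: O-Alkylation of the phenol with a chloromethyl ether (acetal protection); the amide is inert.

Step 14
Reactants: 16 (3R)-7-methoxy-3,5-bis(methoxymethoxy)-2,2-dimethylchromane; 19 (E)-N-methoxy-3-[4-(methoxymethoxy)phenyl]-N-methylprop-2-enamide
Product: 21 (E)-1-[(3R)-7-methoxy-3,5-bis(methoxymethoxy)-2,2-dimethylchroman-6-yl]-3-[4-(methoxymethoxy)phenyl]prop-2-en-1-one, via aryllithium 20 (not isolated)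
Conditions: n-BuLi (1.2 equiv), THF, 0 °C; then 19 (1.3 equiv), −78 to −20 °C; aq NH4Cl
Reagents that add atoms: none
Why: Directed ortho-metalation followed by Weinreb ketone synthesis; C6–H is flanked by the chelating acetal oxygen on C5 and the methoxy group on C7 and should be removed in preference to C8–H, which lies between the methoxy group and the poorly coordinating ring oxygen. The N-methoxy-N-methyl amide takes up one aryl group at the carbonyl and releases the ketone only on work-up, so the E enone arrives intact.

Step 15
Reactants: 21 (E)-1-[(3R)-7-methoxy-3,5-bis(methoxymethoxy)-2,2-dimethylchroman-6-yl]-3-[4-(methoxymethoxy)phenyl]prop-2-en-1-one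
Product: 22 (E)-1-[(3R)-3,5-dihydroxy-7-methoxy-2,2-dimethylchroman-6-yl]-3-(4-hydroxyphenyl)prop-2-en-1-one
Conditions: HCl (3 M aq), MeOH, 40 °C
Reagents that add atoms: none
Why: Acid-catalysed acetal exchange removes the three methoxymethyl groups as dimethoxymethane; the C5 phenol is held in a hydrogen bond to the ketone, which disfavours its conjugate addition to the enone, and the moderate temperature limits flavanone formation.

## Compound list

1 | 2,4,6-trihydroxybenzaldehyde | O=Cc1c(O)cc(O)cc1O | starting material
2 | 2,6-dihydroxy-4-methoxybenzaldehyde | COc1cc(O)c(C=O)c(O)c1 | intermediate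
3 | 2,6-bis(tert-butyldimethylsilyloxy)-4-methoxybenzaldehyde | COc1cc(O[Si](C)(C)C(C)(C)C)c(C=O)c(O[Si](C)(C)C(C)(C)C)c1 | intermediate
4 | [2,6-bis(tert-butyldimethylsilyloxy)-4-methoxyphenyl]methanol | COc1cc(O[Si](C)(C)C(C)(C)C)c(CO)c(O[Si](C)(C)C(C)(C)C)c1 | intermediate
5 | [2,6-bis(tert-butyldimethylsilyloxy)-4-methoxyphenyl]methyl acetate | COc1cc(O[Si](C)(C)C(C)(C)C)c(COC(C)=O)c(O[Si](C)(C)C(C)(C)C)c1 | intermediate
6 | benzyloxyacetic acid | OC(=O)COCc1ccccc1 | starting material
7 | 2-(benzyloxy)-1-(1H-imidazol-1-yl)ethan-1-one | O=C(COCc1ccccc1)n1ccnc1 | intermediate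
8 | 5-(tert-butyldimethylsilyloxy)-3-methoxy-6-methylidenecyclohexa-2,4-dien-1-one | C=C1C(=O)C=C(OC)C=C1O[Si](C)(C)C(C)(C)C | intermediate (not isolated)
9 | (Z)-2-(benzyloxy)-1-[(5aS,10bR)-2-(2,4,6-trimethylphenyl)-5a,10b-dihydro-4H,6H-indeno[2,1-b][1,2,4]triazolo[4,3-d][1,4]oxazin-2-ium-1-yl]ethen-1-olate | [O-]/C(=C\OCc1ccccc1)c1n2c(n[n+]1-c1c(C)cc(C)cc1C)CO[C@H]1Cc3ccccc3[C@H]12 | intermediate (not isolated)
10 | (3R)-3-(benzyloxy)-5-(tert-butyldimethylsilyloxy)-7-methoxychroman-2-one | COc1cc2c(c(O[Si](C)(C)C(C)(C)C)c1)C[C@@H](OCc1ccccc1)C(=O)O2 | intermediate
11 | (3R)-3-(benzyloxy)-5-(tert-butyldimethylsilyloxy)-7-methoxy-2-methylidenechromane | COc1cc2c(c(O[Si](C)(C)C(C)(C)C)c1)C[C@@H](OCc1ccccc1)C(=C)O2 | intermediate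
12 | (3R)-3-(benzyloxy)-5-(tert-butyldimethylsilyloxy)-7-methoxyspiro[chromane-2,1'-cyclopropane] | COc1cc2c(c(O[Si](C)(C)C(C)(C)C)c1)C[C@@H](OCc1ccccc1)C1(CC1)O2 | intermediate
13 | (3R)-5-(tert-butyldimethylsilyloxy)-7-methoxyspiro[chromane-2,1'-cyclopropan]-3-ol | COc1cc2c(c(O[Si](C)(C)C(C)(C)C)c1)C[C@@H](O)C1(CC1)O2 | intermediate (not isolated)
14 | (3R)-5-(tert-butyldimethylsilyloxy)-7-methoxy-2,2-dimethylchroman-3-ol | COc1cc2c(c(O[Si](C)(C)C(C)(C)C)c1)C[C@@H](O)C(C)(C)O2 | intermediate
15 | (3R)-7-methoxy-2,2-dimethylchromane-3,5-diol | COc1cc2c(c(O)c1)C[C@@H](O)C(C)(C)O2 | intermediate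
16 | (3R)-7-methoxy-3,5-bis(methoxymethoxy)-2,2-dimethylchromane | COc1cc2c(c(OCOC)c1)C[C@@H](OCOC)C(C)(C)O2 | intermediate
17 | (E)-4-hydroxycinnamic acid | OC(=O)/C=C/c1ccc(O)cc1 | starting material
18 | (E)-3-(4-hydroxyphenyl)-N-methoxy-N-methylprop-2-enamide | CON(C)C(=O)/C=C/c1ccc(O)cc1 | intermediate
19 | (E)-N-methoxy-3-[4-(methoxymethoxy)phenyl]-N-methylprop-2-enamide | CON(C)C(=O)/C=C/c1ccc(OCOC)cc1 | intermediate
20 | [(3R)-7-methoxy-3,5-bis(methoxymethoxy)-2,2-dimethylchroman-6-yl]lithium | COc1cc2c(c(OCOC)c1[Li])C[C@@H](OCOC)C(C)(C)O2 | intermediate (not isolated)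
21 | (E)-1-[(3R)-7-methoxy-3,5-bis(methoxymethoxy)-2,2-dimethylchroman-6-yl]-3-[4-(methoxymethoxy)phenyl]prop-2-en-1-one | COc1cc2c(c(OCOC)c1C(=O)/C=C/c1ccc(OCOC)cc1)C[C@@H](OCOC)C(C)(C)O2 | intermediate
22 | (E)-1-[(3R)-3,5-dihydroxy-7-methoxy-2,2-dimethylchroman-6-yl]-3-(4-hydroxyphenyl)prop-2-en-1-one | COc1cc2c(c(O)c1C(=O)/C=C/c1ccc(O)cc1)C[C@@H](O)C(C)(C)O2 | target

## Step count and least certain steps

Total: 15 steps. Longest linear sequence: 12 steps (1–4, 6–11, 14, 15). Step 5 and steps 12–13 are side branches.

**Step 6 (key step).**
- Most likely failure: loss of enantiocontrol through a racemic background path, in which the acidic α-alkoxy acyl imidazole is enolised by imidazolide or fluoride without the carbene and adds to the quinone methide on its own.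
- Also possible: slow turnover of the less nucleophilic α-alkoxy enolate, so that the quinone methide oligomerises or is trapped by imidazole; cleavage of the second silyl ether; base-induced epimerisation at C3.
- Fallback, from 4 and 6, returning at 10: alcohol 4 is converted with CBr4/PPh3 at 0 °C into 2-(bromomethyl)-1,3-bis(tert-butyldimethylsilyloxy)-5-methoxybenzene F1, used crude. Acid 6 is coupled through its pivaloyl mixed anhydride with lithiated (4S)-4-benzyl-1,3-oxazolidin-2-one to give (4S)-4-benzyl-3-[(benzyloxy)acetyl]-1,3-oxazolidin-2-one F2. The sodium enolate of F2 (NaN(SiMe3)2, THF, −78 °C) is alkylated by F1 on the face away from the auxiliary's benzyl group (Evans alkylation). This should give (4S)-4-benzyl-3-[(2R)-2-(benzyloxy)-3-[2,6-bis(tert-butyldimethylsilyloxy)-4-methoxyphenyl]propanoyl]-1,3-oxazolidin-2-one F3. Bu4NF buffered with acetic acid removes both silyl groups, and one of the freed phenols closes onto the imide carbonyl with loss of the auxiliary, giving (3R)-3-(benzyloxy)-5-hydroxy-7-methoxychroman-2-one F4. Silylation with TBSCl/imidazole returns 10.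

**Step 7.**
- Most likely failure: migration of the exocyclic enol ether double bond into the ring under traces of acid, which would erase C3. Hydrolysis on silica and incomplete methylenation of the hindered aryl lactone are also possible.
- Fallback, from 10, returning at 14: excess CH3MgBr with CeCl3 (THF, −78 °C) opens the lactone and adds twice, giving 2-[(2R)-2-(benzyloxy)-3-hydroxy-3-methylbutyl]-3-(tert-butyldimethylsilyloxy)-5-methoxyphenol F5. Catalytic TsOH in CH2Cl2 closes the ring by attack of the phenol on the tertiary carbocation, C3 not being involved, to give (3R)-3-(benzyloxy)-5-(tert-butyldimethylsilyloxy)-7-methoxy-2,2-dimethylchromane F6. Hydrogenolysis over Pd/C gives 14.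
- This fallback replaces steps 7–9 as a block, so it also covers wrong-bond cleavage or over-reduction in the cyclopropane hydrogenolysis.

**Step 14.**
- Most likely failure: deprotonation at C8 in competition with C6, because both positions lie between two oxygens. Conjugate addition of the aryllithium to the unsaturated amide is a second possibility.
- Fallback, from 15, returning at 21: magnesium-mediated ortho-formylation (MgCl2, Et3N, paraformaldehyde, MeCN, reflux; Casnati–Skattebøl) can only attack C6, the single free position ortho to the phenol. It gives (3R)-3,5-dihydroxy-7-methoxy-2,2-dimethylchromane-6-carbaldehyde F7. NaH/MOMCl gives (3R)-7-methoxy-3,5-bis(methoxymethoxy)-2,2-dimethylchromane-6-carbaldehyde F8. CH3MgBr gives 1-[(3R)-7-methoxy-3,5-bis(methoxymethoxy)-2,2-dimethylchroman-6-yl]ethan-1-ol F9 (both carbinol epimers). Dess–Martin oxidation gives 1-[(3R)-7-methoxy-3,5-bis(methoxymethoxy)-2,2-dimethylchroman-6-yl]ethan-1-one F10, the same ketone as A7. Claisen–Schmidt condensation of F10 with commercial 4-(methoxymethoxy)benzaldehyde (KOH, EtOH) gives 21.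

**Step 15.**
- Most likely failure: acid-promoted closure of the freed C5 phenol onto the enone (flavanone formation) during the longer exposure needed for the secondary alkyl acetal, or incomplete cleavage of that acetal.
- Fallback, from 16, returning at 22: aryllithium 20 is quenched with N-methoxy-N-methylacetamide to give F10. The acetals are removed at this stage (HCl, MeOH, 50 °C), where no enone is present, to give 1-[(3R)-3,5-dihydroxy-7-methoxy-2,2-dimethylchroman-6-yl]ethan-1-one F11. Base-mediated Claisen–Schmidt condensation of F11 with 4-hydroxybenzaldehyde (aq KOH, EtOH, rt) forms the chalcone 22 last, with no acid step after it.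

**Step 1.**
- Most likely failure: over-methylation at a second oxygen, or C-methylation of the electron-rich ring, making the mono-ether hard to purify.
- Fallback, from 1, returning at 2: exhaustive methylation (excess Me2SO4, K2CO3, acetone, reflux) gives 2,4,6-trimethoxybenzaldehyde F12. AlCl3 (excess, CH2Cl2, reflux) then cleaves only the two ethers ortho to the carbonyl, through the aluminium chelate, leaving the para methyl ether and giving 2.

## Further compounds

F1 | step 6 | 2-(bromomethyl)-1,3-bis(tert-butyldimethylsilyloxy)-5-methoxybenzene | COc1cc(O[Si](C)(C)C(C)(C)C)c(CBr)c(O[Si](C)(C)C(C)(C)C)c1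
F2 | step 6 | (4S)-4-benzyl-3-[(benzyloxy)acetyl]-1,3-oxazolidin-2-one | O=C(COCc1ccccc1)N1[C@@H](Cc2ccccc2)COC1=O
F3 | step 6 | (4S)-4-benzyl-3-[(2R)-2-(benzyloxy)-3-[2,6-bis(tert-butyldimethylsilyloxy)-4-methoxyphenyl]propanoyl]-1,3-oxazolidin-2-one | COc1cc(O[Si](C)(C)C(C)(C)C)c(C[C@@H](OCc2ccccc2)C(=O)N2[C@@H](Cc3ccccc3)COC2=O)c(O[Si](C)(C)C(C)(C)C)c1
F4 | step 6 | (3R)-3-(benzyloxy)-5-hydroxy-7-methoxychroman-2-one | COc1cc2c(c(O)c1)C[C@@H](OCc1ccccc1)C(=O)O2
F5 | step 7 | 2-[(2R)-2-(benzyloxy)-3-hydroxy-3-methylbutyl]-3-(tert-butyldimethylsilyloxy)-5-methoxyphenol | COc1cc(O)c(C[C@@H](OCc2ccccc2)C(C)(C)O)c(O[Si](C)(C)C(C)(C)C)c1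
F6 | step 7 | (3R)-3-(benzyloxy)-5-(tert-butyldimethylsilyloxy)-7-methoxy-2,2-dimethylchromane | COc1cc2c(c(O[Si](C)(C)C(C)(C)C)c1)C[C@@H](OCc1ccccc1)C(C)(C)O2
F7 | step 14 | (3R)-3,5-dihydroxy-7-methoxy-2,2-dimethylchromane-6-carbaldehyde | COc1cc2c(c(O)c1C=O)C[C@@H](O)C(C)(C)O2
F8 | step 14 | (3R)-7-methoxy-3,5-bis(methoxymethoxy)-2,2-dimethylchromane-6-carbaldehyde | COc1cc2c(c(OCOC)c1C=O)C[C@@H](OCOC)C(C)(C)O2
F9 | step 14 | 1-[(3R)-7-methoxy-3,5-bis(methoxymethoxy)-2,2-dimethylchroman-6-yl]ethan-1-ol (both carbinol epimers) | COc1cc2c(c(OCOC)c1C(C)O)C[C@@H](OCOC)C(C)(C)O2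
F10 | step 14 | 1-[(3R)-7-methoxy-3,5-bis(methoxymethoxy)-2,2-dimethylchroman-6-yl]ethan-1-one | COc1cc2c(c(OCOC)c1C(C)=O)C[C@@H](OCOC)C(C)(C)O2
F11 | step 15 | 1-[(3R)-3,5-dihydroxy-7-methoxy-2,2-dimethylchroman-6-yl]ethan-1-one | COc1cc2c(c(O)c1C(C)=O)C[C@@H](O)C(C)(C)O2
F12 | step 1 | 2,4,6-trimethoxybenzaldehyde | COc1cc(OC)c(C=O)c(OC)c1
A1 | alternative 1 | 1-[(3R)-5-hydroxy-7-methoxy-3-(methoxymethoxy)-2,2-dimethylchroman-6-yl]ethan-1-one | COc1cc2c(c(O)c1C(C)=O)C[C@@H](OCOC)C(C)(C)O2
A2 | alternative 1 | (3R)-7-methoxy-3-(methoxymethoxy)-2,2-dimethyl-6-(trimethylsilyl)chroman-5-yl trifluoromethanesulfonate | COc1cc2c(c(OS(=O)(=O)C(F)(F)F)c1[Si](C)(C)C)C[C@@H](OCOC)C(C)(C)O2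
A3 | alternative 1 | acetic acid | CC(=O)O
A4 | alternative 2 | (3R)-3-(tert-butyldimethylsilyloxy)-6-(diethoxymethyl)-7-methoxy-2,2-dimethylchroman-5-ol | CCOC(OCC)c1c(OC)cc2c(c1O)C[C@@H](O[Si](C)(C)C(C)(C)C)C(C)(C)O2
A5 | alternative 2 | 2-diazo-1-[(3R)-3-(tert-butyldimethylsilyloxy)-2,2-dimethyl-3,4-dihydro-2H-pyran-6-yl]ethan-1-one | [N-]=[N+]=CC(=O)C1=CC[C@@H](O[Si](C)(C)C(C)(C)C)C(C)(C)O1
A6 | alternative 2 | 3,3-diethoxy-1-methoxyprop-1-yne | COC#CC(OCC)OCC
A7 | alternative 3 | 1-[(3R)-7-methoxy-3,5-bis(methoxymethoxy)-2,2-dimethylchroman-6-yl]ethan-1-one | COc1cc2c(c(OCOC)c1C(C)=O)C[C@@H](OCOC)C(C)(C)O2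
A8 | alternative 3 | 4-acetyl-2-[(2R)-3-hydroxy-2-(methoxymethoxy)-3-methylbutyl]-5-methoxy-3-(methoxymethoxy)phenyl trifluoromethanesulfonate | COc1cc(OS(=O)(=O)C(F)(F)F)c(C[C@@H](OCOC)C(C)(C)O)c(OCOC)c1C(C)=O
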